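## Structural features

The target (29) is a 14-membered meroterpenoid cyclophane. Ring A, a hydroquinone, is bridged from its ether oxygen O1 to the ortho carbon by the eleven-carbon chain C1'–C11', so the macrocycle consists of two aryl carbons, O1 and C1'–C11'. The chain holds a (2'E)-trisubstituted enoic acid (C2'=C3', carboxyl on C3') and a (6'Z)-trisubstituted alkene (C6'=C7', methyl on C7'), joined through C4'H2–C5'H2 into a 1,5-diene. The only stereocentre, C10' (R, secondary OH), stands directly next to the quaternary C11', whose two methyl groups and tertiary alkyl aryl ether bond to O1 make this the most hindered site. Fragile points are the free para-alkoxyphenol O4–H (oxidation), the tertiary alkyl aryl ether (ionisation by acid), the C1' methylene (benzylic, allylic and γ to the carboxyl, so base can move C2'=C3' towards ring A) and the Z alkene. The real difficulty is to close the 14-membered ring without losing either alkene geometry, and to build the hindered O1–C11' bond beside C10'. The key step uses the fact that C4' is the CH2 on the α-carbon of the enoate, that is, the methylene carbon of a 2-(1-oxyalkyl)acrylate after allylic transposition. Its neighbour C5' is allylic to C6'=C7' and can carry a sulfonyl-stabilised carbanion, so C4'–C5' can be made by SN2' substitution that closes the ring and creates the 2'E enoate at once.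

## Logic of the disconnections

**29 ⇐ 28 ⇐ 27 ⇐ 26.** No skeletal bond is cut. O10'–H is traced back to a silyl ether, C5'–H to C5'–SO2Ph, and the acid and O4–H to a methyl ester and an aryl silyl ether. The sulfonyl group is what makes C5' a carbon nucleophile, and the masks keep three acidic groups away from the carbanion. The demand is removal of the sulfonyl group without moving or isomerising C6'=C7'. Dissolving-metal cleavage of allylic sulfones tends to scramble the alkene, so hydride substitution through an allyl-palladium complex is planned. It is run on the acid 27, because LiBHEt3 would reduce the ester of 26. Hydroxide removes the aryl silyl ether together with the ester; this is accepted and planned for.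

**26 ⇐ 24.** The C4'–C5' bond is cut. It is the only C–C bond of the ring that is flanked by a latent electrophile (acrylate CH2) and a latent nucleophile (allylic sulfone), and cutting it opens the macrocycle to an acyclic chain on ring A. Checked against 29, compound 26 has the right ring size, 6'Z and 2'E geometry and 10'R configuration. It must be added that 24 is a pair of C2' epimers and that a stereocentre does arise at C5' of 26; it is not controlled and is erased in step 19. The forward step must attack C4' and not C2', through the sulfur-bearing carbon, and must be free of nucleophilic amines, which would transpose the allyl system twice and deliver the carbanion to C2'.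

**24 ⇐ 23 ⇐ 21 + 22.** The C2'–C3' bond and the carbonate C–O bond are cut. This removes the whole acrylate unit in one Morita–Baylis–Hillman step and leaves an arylacetaldehyde. The forward step must cope with an enolisable, hindered aldehyde and with the acidic C5'–H2 of the sulfone.

**21 ⇐ 20 ⇐ 19.** Only the oxidation level of C2' and its silyl ether change. The demand is cleavage of a primary silyl ether beside a hindered secondary one and an aryl one.

**19 ⇐ 12 + 17.** The C7'–C8' bond is cut (sp3–sp2, B-alkyl Suzuki–Miyaura). This divides the chain into a ring-A fragment with the stereocentre and a four-carbon Z-iodoalkene that already carries the sulfone. A C9'-metallated five-carbon unit would instead need a protected C5' oxygen to be unmasked and exchanged for the sulfone after coupling. The forward step must retain the Z geometry and tolerate the allylic sulfone and the aryl silyl ether.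

**17 ⇐ 15 ⇐ 13.** The C5'–S and C7'–I bonds are cut. Hydroxyl-directed trans-hydroalumination of the alkyne fixes the Z geometry, which every later step only has to retain.

**12 ⇐ 11 ⇐ 10.** The C10'–H bond is cut. The stereocentre comes from reagent-controlled reduction of a ketone whose two flanks (quaternary C11' against vinyl) differ strongly in size.

**10 ⇐ 8 + 9.** The C9'–C10' bond is cut (acyl substitution on a Weinreb amide), which adds C8' and C9' as a vinyl group that later serves the hydroboration.

**8 ⇐ 7 ⇐ 6 ⇐ 4 + 5.** The O1–C11' bond is cut. The hindered ether is made first, on a simple phenol, with a tertiary α-bromo ester whose carbonyl activates the tertiary carbon and later becomes C10'. O1–H must be the only free phenol, and the base must spare the O4 silyl ether.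

**4 ⇐ 3 ⇐ 2 ⇐ 1.** The lactone C–O bond is the point: lactonisation ties up O1 and the carboxyl of 1, so O4 can be silylated alone, and reduction then frees O1–H and the C2' alcohol together.

## Other disconnections considered

**Alternative 1:** The cut is at both C11'–CH3 bonds, with the ring closed beforehand as the 14-membered aryl lactone A1 (C11' as the carbonyl on O1). The forward key step turns A1 into the tris-silyl macrocyclic tertiary ether A2 in one flask: methylenation of the lactone carbonyl by Cp2TiMe2, HCl addition across the new C=C, and replacement of chloride by methyl from AlMe3.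
- In its favour: macrolactonisation is the most dependable way to close a 14-membered ring. No substitution at a tertiary carbon is needed to form the O1–C11' link. C10' would be carried in from an α-oxygenated acid unit.
- Against it here: after HCl addition the aryloxide on C11' is itself a good leaving group, so ionisation may open the ring instead of accepting methyl. Under acid the new C=C can move to C10'=C11', which would erase the stereocentre. HCl and AlMe3 meet two trisubstituted alkenes. Cp2TiMe2 tolerates no second carbonyl, so C3' must travel as CH2OSi and be re-oxidised in two steps at the end beside a hydroquinone.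
- Comparison: on reliability of the ring closure it is the better plan, and it creates no temporary stereocentre. On mechanism the chosen plan does one C–C bond formation at an unhindered CH2 under base, while this one does three operations at the most hindered carbon under acid. On step economy the saved sulfone removal is cancelled by the re-oxidation of C3', so the two are about equal.

**Alternative 2:** The cut is at O1–C11'. Under mild acid the free O1–H of the seco (10'R)-epoxy phenol A3 opens the epoxide at its tertiary carbon to give the O4-pivaloyl derivative of the target's ethyl ester, A4, with C10' untouched.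
- In its favour: it follows the likely biogenesis and is the shortest plan. The chain is an intact farnesyl-type unit, C10' comes from a reagent-controlled epoxidation, O10' needs no protecting group, and attack at the tertiary carbon is the electronically preferred mode under acid.
- Against it here: the activated epoxide sits where C6'=C7' can attack C11' through a six-membered transition state, the classical cation–olefin cyclisation, which is entropically far ahead of a 14-membered etherification. Hydride shift to a C10' ketone, elimination, and C-alkylation of the electron-rich ring A are further intramolecular competitors that dilution cannot suppress.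
- Comparison: on step count, atom economy and absence of an auxiliary group it is clearly the better plan. The source of stereocontrol is equal (reagent control in both). On mechanism it is the weaker one, a cationic process with several low-barrier exits against an anionic process with one reactive pair. The chosen plan is longer but its ring closure does not compete with a six-membered alternative.

**Alternative 3:** The cut is at the aryl C–O1 bond. The potassium alkoxide of the seco fluoro aldehyde acid A5 (C11' tertiary OH, O10' methoxymethyl) displaces fluoride para to the formyl group and gives the formyl macrocyclic ether acid A6. The formyl group later becomes O4–H by Dakin oxidation.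
- In its favour: the tertiary carbon is not the electrophilic site, so ionisation and elimination at C11' do not arise. Macro-etherification by nucleophilic aromatic substitution is an established ring closure, and the activating group is a latent form of the phenol.
- Against it here: a tertiary alkoxide attacking next to an ortho substituent, with only a formyl activator, needs heat in a dipolar solvent. Under those conditions the alkoxide can add to or transfer hydride to the aldehyde and can deprotonate C1', moving C2'=C3'. The carboxylate makes a poorly soluble dianion. The peroxide oxidation must spare two alkenes, and removal of the methoxymethyl group needs acid beside the tertiary alkyl aryl ether.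
- Comparison: on structure it is the better plan in one respect, since it forms the hindered ether and the ring in a single step. The number of steps after ring closure is about equal to the three of the chosen plan. On mechanism the chosen plan attacks an unhindered CH2 at low temperature, while this one forces a hindered nucleophile onto a weakly activated arene, and its final acid step threatens the O1–C11' bond.

Key step: step 17

Remark on the chemistry: locants C1'–C11' run from the benzylic CH2 to CMe2, O1 is the ether oxygen and O4 the phenolic oxygen of ring A; TBSO = tert-butyldimethylsilyloxy, TIPSO = triisopropylsilyloxy. Compounds 23–25 are taken as mixtures of C2' epimers and 25–27 as mixtures of C5' epimers, because both centres are erased before the end.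

## Route

Step 1
Reactants: 1 homogentisic acid
Product: 2 homogentisic lactone (5-hydroxy-1-benzofuran-2(3H)-one)
Conditions: TsOH·H2O (cat.), toluene/dioxane, reflux, Dean–Stark
Reagents that add atoms: none
Why: Acid-catalysed lactonisation (intramolecular Fischer esterification) can only engage the ortho phenol, so O1 and the carboxyl are tied up in a five-membered aryl lactone and O4–H is left as the single free hydroxyl.

Step 2
Reactants: 2 homogentisic lactone
Product: 3 5-(triisopropylsilyloxy)-1-benzofuran-2(3H)-one
Conditions: TIPSCl, imidazole, CH2Cl2, 0 → 23 °C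
Reagents that add atoms: triisopropylsilyl chloride, CC(C)[Si](Cl)(C(C)C)C(C)C
Why: Standard silyl ether formation on a phenol; the hindered triisopropylsilyl group is chosen because it has to survive carbonate, organomagnesium, borane, mild acid and amide base up to step 17.

Step 3
Reactants: 3 5-(triisopropylsilyloxy)-1-benzofuran-2(3H)-one
Product: 4 2-(2-hydroxyethyl)-4-(triisopropylsilyloxy)phenol
Conditions: LiBH4, THF, 0 → 23 °C; aq. NH4Cl
Reagents that add atoms: none
Why: Hydride reduction of the aryl ester (lactone) releases O1–H and the C2' primary alcohol in one operation; the aryl silyl ether is inert to borohydride.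

Step 4
Reactants: 4 2-(2-hydroxyethyl)-4-(triisopropylsilyloxy)phenol; 5 ethyl 2-bromo-2-methylpropanoate
Product: 6 ethyl 2-[2-(2-hydroxyethyl)-4-(TIPSO)phenoxy]-2-methylpropanoate
Conditions: Cs2CO3, 5 (3 equiv), MeCN (anhydrous), 60 °C
Reagents that add atoms: none
Why: Williamson-type O-alkylation of the caesium phenoxide with the tertiary α-bromo ester, the standard entry to 2-aryloxy-2-methylpropanoates; carbonate deprotonates only the phenol, so the primary alcohol stays free, and excess bromide makes up for loss by elimination.

Step 5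
Reactants: 6 ethyl 2-[2-(2-hydroxyethyl)-4-(TIPSO)phenoxy]-2-methylpropanoate
Product: 7 ethyl 2-{2-[2-(TBSO)ethyl]-4-(TIPSO)phenoxy}-2-methylpropanoate
Conditions: TBSCl, imidazole, CH2Cl2, 23 °C
Reagents that add atoms: tert-butyldimethylsilyl chloride, CC(C)(C)[Si](C)(C)Cl
Why: Silyl ether formation masks the C2' alcohol for the organomagnesium and borane steps; as a primary TBS ether it can later be removed by mild acid beside the hindered secondary TBS ether and the aryl TIPS ether.

Step 6
Reactants: 7 ethyl 2-{2-[2-(TBSO)ethyl]-4-(TIPSO)phenoxy}-2-methylpropanoate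
Product: 8 2-{2-[2-(TBSO)ethyl]-4-(TIPSO)phenoxy}-N-methoxy-N,2-dimethylpropanamide
Conditions: MeNH(OMe)·HCl, i-PrMgCl, THF, −20 → 0 °C
Reagents that add atoms: N,O-dimethylhydroxylamine hydrochloride, CNOC.Cl
Why: Direct aminolysis of the ester by the chloromagnesium amide (Weinreb amide synthesis); the α-aryloxy group activates the hindered ester and there is no α-hydrogen to enolise.

Step 7
Reactants: 8 2-{2-[2-(TBSO)ethyl]-4-(TIPSO)phenoxy}-N-methoxy-N,2-dimethylpropanamide; 9 vinylmagnesium bromide
Product: 10 4-{2-[2-(TBSO)ethyl]-4-(TIPSO)phenoxy}-4-methylpent-1-en-3-one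
Conditions: THF, −78 → 0 °C; inverse quench into cold 1 M HCl
Reagents that add atoms: none
Why: Weinreb ketone synthesis: the chelated tetrahedral adduct resists a second addition and collapses to the vinyl ketone on quench; the cold acidic quench keeps the liberated amine protonated so that it cannot add to the enone.

Step 8
Reactants: 10 4-{2-[2-(TBSO)ethyl]-4-(TIPSO)phenoxy}-4-methylpent-1-en-3-one
Product: 11 (3R)-4-{2-[2-(TBSO)ethyl]-4-(TIPSO)phenoxy}-4-methylpent-1-en-3-ol
Conditions: (S)-2-methyl-CBS-oxazaborolidine (0.2 equiv), catecholborane, toluene, −78 °C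
Reagents that add atoms: none
Why: Corey–Bakshi–Shibata reduction; the ketone should bind the (S)-oxazaborolidine with the quaternary C11' group as the large and vinyl as the small substituent, so hydride goes to the face that gives 10'R (the same sense as acetophenone to (R)-1-phenylethanol). Catecholborane at −78 °C does not hydroborate the vinyl group.

Step 9
Reactants: 11 (3R)-4-{2-[2-(TBSO)ethyl]-4-(TIPSO)phenoxy}-4-methylpent-1-en-3-ol
Product: 12 (3R)-3-(TBSO)-4-{2-[2-(TBSO)ethyl]-4-(TIPSO)phenoxy}-4-methylpent-1-ene
Conditions: TBSOTf, 2,6-lutidine, CH2Cl2, −78 → 0 °C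
Reagents that add atoms: tert-butyldimethylsilyl trifluoromethanesulfonate, CC(C)(C)[Si](C)(C)OS(=O)(=O)C(F)(F)F
Why: Silylation of a hindered secondary alcohol with a silyl triflate and a non-nucleophilic base; no bond to C10' is broken, so the configuration is kept.

Step 10
Reactants: 13 but-2-yn-1-ol
Product: 15 (2Z)-3-iodobut-2-en-1-ol, via cyclic vinylaluminate 14 (not isolated)
Conditions: NaAlH2(OCH2CH2OMe)2, THF, 0 → 23 °C; then I2, −78 → 0 °C
Reagents that add atoms: iodine, II
Why: Hydroxyl-directed trans-hydroalumination of the propargylic alcohol puts aluminium on C3 cis to the CH2O group in a five-membered aluminate, and iodinolysis with retention gives the Z vinyl iodide; this fixes the later 6'Z geometry.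

Step 11
Reactants: 15 (2Z)-3-iodobut-2-en-1-ol
Product: 17 [(2Z)-3-iodobut-2-en-1-yl]sulfonylbenzene, via allylic mesylate 16 (not isolated)
Conditions: MsCl, Et3N, THF, −20 °C; then PhSO2Na, Bu4NI (cat.), DMF, 23 °C
Reagents that add atoms: sodium benzenesulfinate, [Na+].[O-]S(=O)c1ccccc1
Why: Sulfonate formation followed by SN2 displacement at the primary allylic carbon by the sulfur of benzenesulfinate gives the allylic sulfone; the electron-poor iodoalkene disfavours ionisation, so the Z geometry should be kept.

Step 12
Reactants: 12 (3R)-3-(TBSO)-4-{2-[2-(TBSO)ethyl]-4-(TIPSO)phenoxy}-4-methylpent-1-ene; 17 [(2Z)-3-iodobut-2-en-1-yl]sulfonylbenzene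
Product: 19 1-{[(3R,6Z)-3-(TBSO)-2,6-dimethyl-8-(phenylsulfonyl)oct-6-en-2-yl]oxy}-2-[2-(TBSO)ethyl]-4-(TIPSO)benzene, via alkylborane 18 (not isolated)
Conditions: 9-BBN, THF, 23 → 40 °C; then 17, Pd(dppf)Cl2 (cat.), AsPh3 (cat.), 3 M aq. K3PO4, DMF, 23 °C
Reagents that add atoms: none
Why: Anti-Markovnikov hydroboration of the monosubstituted alkene puts boron on C8', and B-alkyl Suzuki–Miyaura coupling with the vinyl iodide forms C7'–C8' with retention of alkene geometry. Oxidative addition of zerovalent palladium into C–I is far faster than ionisation of the allylic sulfone, and phosphate instead of hydroxide spares the aryl silyl ether.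

Step 13
Reactants: 19 1-{[(3R,6Z)-3-(TBSO)-2,6-dimethyl-8-(phenylsulfonyl)oct-6-en-2-yl]oxy}-2-[2-(TBSO)ethyl]-4-(TIPSO)benzene
Product: 20 2-(2-{[(3R,6Z)-3-(TBSO)-2,6-dimethyl-8-(phenylsulfonyl)oct-6-en-2-yl]oxy}-5-(TIPSO)phenyl)ethanol
Conditions: camphorsulfonic acid (0.1 equiv), MeOH/CH2Cl2 (1:1), 0 °C
Reagents that add atoms: none
Why: Acid-catalysed methanolysis of a silyl ether; the unhindered primary TBS ether reacts much faster than the neopentyl-type secondary one at C10', and the aryl TIPS ether is stable to mild acid.

Step 14
Reactants: 20 2-(2-{[(3R,6Z)-3-(TBSO)-2,6-dimethyl-8-(phenylsulfonyl)oct-6-en-2-yl]oxy}-5-(TIPSO)phenyl)ethanol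
Product: 21 (2-{[(3R,6Z)-3-(TBSO)-2,6-dimethyl-8-(phenylsulfonyl)oct-6-en-2-yl]oxy}-5-(TIPSO)phenyl)acetaldehyde
Conditions: Dess–Martin periodinane, NaHCO3, CH2Cl2, 0 → 23 °C
Reagents that add atoms: none
Why: Dess–Martin oxidation of a primary alcohol stops at the aldehyde under buffered, non-enolising conditions; the sensitive arylacetaldehyde is used at once.

Step 15
Reactants: 21 (2-{[(3R,6Z)-3-(TBSO)-2,6-dimethyl-8-(phenylsulfonyl)oct-6-en-2-yl]oxy}-5-(TIPSO)phenyl)acetaldehyde; 22 methyl acrylate
Product: 23 methyl 3-hydroxy-2-methylidene-4-(2-{[(3R,6Z)-3-(TBSO)-2,6-dimethyl-8-(phenylsulfonyl)oct-6-en-2-yl]oxy}-5-(TIPSO)phenyl)butanoate (both C2' epimers)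
Conditions: quinuclidine (0.5 equiv), MeOH (1 equiv), 22 (neat, excess), 23 °C
Reagents that add atoms: none
Why: Morita–Baylis–Hillman reaction: the amine adds to the acrylate, the ammonium enolate adds to the aldehyde and loss of the amine gives the 2-(1-hydroxyalkyl)acrylate, a reaction known for phenylacetaldehydes. The new C2' carbinol centre is not controlled and need not be, because it becomes sp2 in step 17.

Step 16
Reactants: 23 methyl 3-hydroxy-2-methylidene-4-(aryl)butanoate (both C2' epimers)
Product: 24 methyl 3-(tert-butoxycarbonyloxy)-2-methylidene-4-(2-{[(3R,6Z)-3-(TBSO)-2,6-dimethyl-8-(phenylsulfonyl)oct-6-en-2-yl]oxy}-5-(TIPSO)phenyl)butanoate (both C2' epimers)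
Conditions: Boc2O, DMAP (0.05 equiv), CH2Cl2, 0 °C
Reagents that add atoms: di-tert-butyl dicarbonate, CC(C)(C)OC(=O)OC(=O)OC(C)(C)C
Why: DMAP-catalysed acylation of the secondary allylic alcohol gives the tert-butyl carbonate, the usual leaving group for SN2' chemistry of Baylis–Hillman adducts; low temperature and little DMAP guard against amine-triggered substitution before the amine is washed out.

Step 17
Reactants: 24 methyl 3-(tert-butoxycarbonyloxy)-2-methylidene-4-(aryl)butanoate (both C2' epimers)
Product: 26 (2'E,6'Z,10'R)-5'-(phenylsulfonyl)-O4-TIPS-O10'-TBS derivative of the target's methyl ester (both C5' epimers), via lithiated sulfone 25 (not isolated)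
Conditions: slow addition of 24 to LiN(SiMe3)2 (1.2 equiv), THF (final 2 mM), −40 → −20 °C; aq. NH4Cl
Reagents that add atoms: none
Why: LiN(SiMe3)2 removes a C5' proton α to the sulfone, by far the most acidic C–H of 24, to give 25. The carbanion adds in conjugate fashion to the unsubstituted acrylate terminus C4', and the ester enolate so formed expels tert-butyl carbonate from C2' (E1cB), an overall SN2' substitution that makes C4'–C5'. The closest known reactions are SN2' alkylations of Baylis–Hillman acetates and carbonates by stabilised carbanions and sulfone-carbanion closures of 14-membered terpenoid rings. The single ring closed is the 14-membered one, in the 14-endo-trig mode with respect to C3'=C4'; slow addition at high dilution favours it, and the Z alkene and the ortho-disubstituted ring A act as turn elements. No stereocentre of the target is formed: C5' arises uncontrolled, both C2' epimers converge, and C10' is not involved. Attack through C5' and not C7' follows from the sulfonyl group, which localises the charge on the sulfur-bearing carbon and keeps the 6'Z geometry at low temperature. The 2'E geometry follows from the elimination step, in which ester-derived Baylis–Hillman electrophiles place the C1' substituent anti to the ester. Attack at C4' and not at C2' requires that no nucleophilic amine or phosphine is present, since such a catalyst would transpose the allyl system twice.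

Step 18
Reactants: 26 (2'E,6'Z,10'R)-5'-(phenylsulfonyl)-O4-TIPS-O10'-TBS derivative of the target's methyl ester (both C5' epimers)
Product: 27 (2'E,6'Z,10'R)-5'-(phenylsulfonyl)-O10'-TBS derivative of the target (both C5' epimers)
Conditions: LiOH·H2O (10 equiv), THF/MeOH/H2O (2:1:1), argon, 40 °C; then pH 4
Reagents that add atoms: lithium hydroxide monohydrate, [Li+].[OH-].O
Why: Saponification of the methyl ester; under the same conditions hydroxide cleaves the base-labile aryl silyl ether, while the alkyl TBS ether, the sulfone and the enoate geometry should be unaffected. Any aryl silyl ether that remains would fall off in step 20.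

Step 19
Reactants: 27 (2'E,6'Z,10'R)-5'-(phenylsulfonyl)-O10'-TBS derivative of the target (both C5' epimers)
Product: 28 (2'E,6'Z,10'R)-O10'-TBS derivative of the target
Conditions: PdCl2(dppp) (0.1 equiv), LiBHEt3 (6 equiv), THF, −20 → 0 °C
Reagents that add atoms: none
Why: Palladium-catalysed hydride substitution of an allylic sulfone: zerovalent palladium, formed from PdCl2(dppp) and hydride, ionises the C5'–S bond and LiBHEt3 delivers hydride to the less substituted allyl terminus C5'. This method is known to keep the position and geometry of trisubstituted alkenes, and the lithium carboxylate and phenoxide formed by the first equivalents of hydride are inert to the reagent.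

Step 20
Reactants: 28 (2'E,6'Z,10'R)-O10'-TBS derivative of the target
Product: 29 target (2'E,6'Z,10'R)
Conditions: Bu4NF, THF, 50 °C; aq. NH4Cl
Reagents that add atoms: none
Why: Fluoride-induced cleavage of the remaining silyl ether (Si–F bond formation); warming is planned because the C10' ether is flanked by a quaternary carbon, and C10' itself is not touched.

## Compound list

1 | homogentisic acid (2,5-dihydroxyphenylacetic acid) | OC(=O)Cc1cc(O)ccc1O | starting material
2 | homogentisic lactone (5-hydroxy-1-benzofuran-2(3H)-one) | O=C1Cc2cc(O)ccc2O1 | intermediate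
3 | 5-(triisopropylsilyloxy)-1-benzofuran-2(3H)-one | O=C1Cc2cc(O[Si](C(C)C)(C(C)C)C(C)C)ccc2O1 | intermediate
4 | 2-(2-hydroxyethyl)-4-(triisopropylsilyloxy)phenol | OCCc1cc(O[Si](C(C)C)(C(C)C)C(C)C)ccc1O | intermediate
5 | ethyl 2-bromo-2-methylpropanoate | CCOC(=O)C(C)(C)Br | starting material
6 | ethyl 2-[2-(2-hydroxyethyl)-4-(TIPSO)phenoxy]-2-methylpropanoate | CCOC(=O)C(C)(C)Oc1ccc(O[Si](C(C)C)(C(C)C)C(C)C)cc1CCO | intermediate
7 | ethyl 2-{2-[2-(TBSO)ethyl]-4-(TIPSO)phenoxy}-2-methylpropanoate | CCOC(=O)C(C)(C)Oc1ccc(O[Si](C(C)C)(C(C)C)C(C)C)cc1CCO[Si](C)(C)C(C)(C)C | intermediate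
8 | 2-{2-[2-(TBSO)ethyl]-4-(TIPSO)phenoxy}-N-methoxy-N,2-dimethylpropanamide | CON(C)C(=O)C(C)(C)Oc1ccc(O[Si](C(C)C)(C(C)C)C(C)C)cc1CCO[Si](C)(C)C(C)(C)C | intermediate
9 | vinylmagnesium bromide | C=C[Mg]Br | starting material
10 | 4-{2-[2-(TBSO)ethyl]-4-(TIPSO)phenoxy}-4-methylpent-1-en-3-one | C=CC(=O)C(C)(C)Oc1ccc(O[Si](C(C)C)(C(C)C)C(C)C)cc1CCO[Si](C)(C)C(C)(C)C | intermediate
11 | (3R)-4-{2-[2-(TBSO)ethyl]-4-(TIPSO)phenoxy}-4-methylpent-1-en-3-ol | C=C[C@@H](O)C(C)(C)Oc1ccc(O[Si](C(C)C)(C(C)C)C(C)C)cc1CCO[Si](C)(C)C(C)(C)C | intermediate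
12 | (3R)-3-(TBSO)-4-{2-[2-(TBSO)ethyl]-4-(TIPSO)phenoxy}-4-methylpent-1-ene | C=C[C@@H](O[Si](C)(C)C(C)(C)C)C(C)(C)Oc1ccc(O[Si](C(C)C)(C(C)C)C(C)C)cc1CCO[Si](C)(C)C(C)(C)C | intermediate
13 | but-2-yn-1-ol | CC#CCO | starting material
14 | sodium 2,2-bis(2-methoxyethoxy)-3-methyl-2,5-dihydro-1,2-oxaluminol-2-uide (cyclic vinylaluminate) | CC1=CCO[Al-]1(OCCOC)OCCOC.[Na+] | intermediate
15 | (2Z)-3-iodobut-2-en-1-ol | C/C(I)=C/CO | intermediate
16 | (2Z)-3-iodobut-2-en-1-yl methanesulfonate | C/C(I)=C/COS(C)(=O)=O | intermediate
17 | [(2Z)-3-iodobut-2-en-1-yl]sulfonylbenzene | C/C(I)=C/CS(=O)(=O)c1ccccc1 | intermediate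
18 | 9-[(3R)-3-(TBSO)-4-{2-[2-(TBSO)ethyl]-4-(TIPSO)phenoxy}-4-methylpentyl]-9-borabicyclo[3.3.1]nonane | CC(C)(C)[Si](C)(C)OCCc1cc(O[Si](C(C)C)(C(C)C)C(C)C)ccc1OC(C)(C)[C@H](O[Si](C)(C)C(C)(C)C)CCB1C2CCCC1CCC2 | intermediate
19 | 1-{[(3R,6Z)-3-(TBSO)-2,6-dimethyl-8-(phenylsulfonyl)oct-6-en-2-yl]oxy}-2-[2-(TBSO)ethyl]-4-(TIPSO)benzene | CC(C)(C)[Si](C)(C)OCCc1cc(O[Si](C(C)C)(C(C)C)C(C)C)ccc1OC(C)(C)[C@H](O[Si](C)(C)C(C)(C)C)CC/C(C)=C\CS(=O)(=O)c1ccccc1 | intermediate
20 | 2-(2-{[(3R,6Z)-3-(TBSO)-2,6-dimethyl-8-(phenylsulfonyl)oct-6-en-2-yl]oxy}-5-(TIPSO)phenyl)ethanol | OCCc1cc(O[Si](C(C)C)(C(C)C)C(C)C)ccc1OC(C)(C)[C@H](O[Si](C)(C)C(C)(C)C)CC/C(C)=C\CS(=O)(=O)c1ccccc1 | intermediate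
21 | (2-{[(3R,6Z)-3-(TBSO)-2,6-dimethyl-8-(phenylsulfonyl)oct-6-en-2-yl]oxy}-5-(TIPSO)phenyl)acetaldehyde | O=CCc1cc(O[Si](C(C)C)(C(C)C)C(C)C)ccc1OC(C)(C)[C@H](O[Si](C)(C)C(C)(C)C)CC/C(C)=C\CS(=O)(=O)c1ccccc1 | intermediate
22 | methyl acrylate | C=CC(=O)OC | starting material
23 | methyl 3-hydroxy-2-methylidene-4-(2-{[(3R,6Z)-3-(TBSO)-2,6-dimethyl-8-(phenylsulfonyl)oct-6-en-2-yl]oxy}-5-(TIPSO)phenyl)butanoate (both C2' epimers) | C=C(C(=O)OC)C(O)Cc1cc(O[Si](C(C)C)(C(C)C)C(C)C)ccc1OC(C)(C)[C@H](O[Si](C)(C)C(C)(C)C)CC/C(C)=C\CS(=O)(=O)c1ccccc1 | intermediate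
24 | methyl 3-(tert-butoxycarbonyloxy)-2-methylidene-4-(2-{[(3R,6Z)-3-(TBSO)-2,6-dimethyl-8-(phenylsulfonyl)oct-6-en-2-yl]oxy}-5-(TIPSO)phenyl)butanoate (both C2' epimers; cyclisation precursor) | C=C(C(=O)OC)C(OC(=O)OC(C)(C)C)Cc1cc(O[Si](C(C)C)(C(C)C)C(C)C)ccc1OC(C)(C)[C@H](O[Si](C)(C)C(C)(C)C)CC/C(C)=C\CS(=O)(=O)c1ccccc1 | intermediate
25 | C5'-lithio derivative of 24 (lithiated sulfone) | C=C(C(=O)OC)C(OC(=O)OC(C)(C)C)Cc1cc(O[Si](C(C)C)(C(C)C)C(C)C)ccc1OC(C)(C)[C@H](O[Si](C)(C)C(C)(C)C)CC/C(C)=C\C([Li])S(=O)(=O)c1ccccc1 | intermediate
26 | (2'E,6'Z,10'R)-5'-(phenylsulfonyl)-O4-TIPS-O10'-TBS derivative of the target's methyl ester (both C5' epimers) | C/C1=C/C(S(=O)(=O)c3ccccc3)C/C(C(=O)OC)=C\Cc2cc(O[Si](C(C)C)(C(C)C)C(C)C)ccc2OC(C)(C)[C@H](O[Si](C)(C)C(C)(C)C)CC1 | intermediate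
27 | (2'E,6'Z,10'R)-5'-(phenylsulfonyl)-O10'-TBS derivative of the target (both C5' epimers) | C/C1=C/C(S(=O)(=O)c3ccccc3)C/C(C(=O)O)=C\Cc2cc(O)ccc2OC(C)(C)[C@H](O[Si](C)(C)C(C)(C)C)CC1 | intermediate
28 | (2'E,6'Z,10'R)-O10'-TBS derivative of the target | C/C1=C/CC/C(C(=O)O)=C\Cc2cc(O)ccc2OC(C)(C)[C@H](O[Si](C)(C)C(C)(C)C)CC1 | intermediate
29 | target (2'E,6'Z,10'R) | C/C1=C/CC/C(C(=O)O)=C\Cc2cc(O)ccc2OC(C)(C)[C@H](O)CC1 | target

## Step count and least certain steps

Total: 20 steps. Longest linear sequence: 18 steps (steps 1–9 and 12–20 from 1); steps 10–11 make fragment 17, which joins at step 12.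

**Step 17 (key step).** Most likely to go wrong: intermolecular conjugate addition (oligomers) outrunning the 14-membered closure, or addition of the amide base to the acrylate before proton transfer from C5'.
Fallback: form C4'–C5' between two molecules and close the ring at C7'–C8' instead.
- Setting out from 12, the primary silyl ether is cleaved (camphorsulfonic acid, MeOH) to 2-(2-{[(3R)-3-(TBSO)-2-methylpent-4-en-2-yl]oxy}-5-(TIPSO)phenyl)ethanol F1.
- Dess–Martin oxidation gives the corresponding arylacetaldehyde F2.
- The Morita–Baylis–Hillman reaction with 22 gives the hydroxy acrylate F3, and Boc2O/DMAP gives its tert-butyl carbonate F4.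
- The lithio derivative of 17 (LiN(SiMe3)2, THF, −78 °C) then attacks C4' of F4 in an intermolecular SN2' reaction, where dilution is no issue, to give the seco iodo diene ester F5.
- 9-BBN adds to the terminal vinyl group to give the C8' alkylborane F6 (not isolated).
- Intramolecular B-alkyl Suzuki–Miyaura coupling under high dilution (Pd(dppf)Cl2, AsPh3, aq. K3PO4, DMF/THF) closes the ring and comes back to the route at 26.

**Step 15.** Most likely to go wrong: slow addition of the ammonium enolate to a hindered, enolisable arylacetaldehyde, so that self-aldol condensation and base-triggered Michael addition of C5'–H to the acrylate take over.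
Fallback: stoichiometric vinyl-metal addition instead of amine catalysis. Setting out from 21, methyl propiolate is hydroaluminated at its α-carbon with i-Bu2AlH and N-methylmorpholine N-oxide (THF, 0 °C) to diisobutyl[1-(methoxycarbonyl)ethenyl]alane F7. F7 adds to the aldehyde under non-basic conditions and comes back to the route at 23.

**Step 8.** Most likely to go wrong: insufficient facial discrimination between the quaternary group and the vinyl group, or conjugate reduction of the enone.
Fallback: set C10' on an ynone by transfer hydrogenation.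
- Setting out from 8, LiC≡CSiMe3 gives 4-{2-[2-(TBSO)ethyl]-4-(TIPSO)phenoxy}-4-methyl-1-(trimethylsilyl)pent-1-yn-3-one F8.
- Noyori transfer hydrogenation with RuCl[(S,S)-TsDPEN](p-cymene) in i-PrOH, with the alkyne taking the place of the aryl group in the usual model, should give the (3R)-propargylic alcohol F9.
- K2CO3/MeOH removes the C-silyl group to give the (3R)-terminal alkynol F10.
- Semi-hydrogenation (H2, Pd/CaCO3 poisoned with Pb(OAc)2, quinoline) comes back to the route at 11.

**Step 19.** Most likely to go wrong: hydride delivery to C7' or syn–anti interconversion of the allyl-palladium intermediate (loss of position or geometry of C6'=C7'), β-hydride elimination to a diene, or capture of the allyl complex by the C3' carboxylate.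
Fallback: reductive cleavage by single-electron transfer instead of allyl-palladium chemistry. Setting out from 27, Na(Hg) with Na2HPO4 in MeOH/THF at −20 °C cleaves the C5'–S bond; the carboxylate is too electron-rich to be reduced, and the sequence comes back to the route at 28 with no new compound.

## Further compounds

F1 | step 17 | 2-(2-{[(3R)-3-(TBSO)-2-methylpent-4-en-2-yl]oxy}-5-(TIPSO)phenyl)ethanol | OCCc1cc(O[Si](C(C)C)(C(C)C)C(C)C)ccc1OC(C)(C)[C@H](O[Si](C)(C)C(C)(C)C)C=C
F2 | step 17 | (2-{[(3R)-3-(TBSO)-2-methylpent-4-en-2-yl]oxy}-5-(TIPSO)phenyl)acetaldehyde | O=CCc1cc(O[Si](C(C)C)(C(C)C)C(C)C)ccc1OC(C)(C)[C@H](O[Si](C)(C)C(C)(C)C)C=C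
F3 | step 17 | methyl 3-hydroxy-2-methylidene-4-(2-{[(3R)-3-(TBSO)-2-methylpent-4-en-2-yl]oxy}-5-(TIPSO)phenyl)butanoate (both C3 epimers) | C=C(C(=O)OC)C(O)Cc1cc(O[Si](C(C)C)(C(C)C)C(C)C)ccc1OC(C)(C)[C@H](O[Si](C)(C)C(C)(C)C)C=C
F4 | step 17 | methyl 3-(tert-butoxycarbonyloxy)-2-methylidene-4-(2-{[(3R)-3-(TBSO)-2-methylpent-4-en-2-yl]oxy}-5-(TIPSO)phenyl)butanoate (both C3 epimers) | C=C(C(=O)OC)C(OC(=O)OC(C)(C)C)Cc1cc(O[Si](C(C)C)(C(C)C)C(C)C)ccc1OC(C)(C)[C@H](O[Si](C)(C)C(C)(C)C)C=C
F5 | step 17 | methyl (5Z)-6-iodo-4-(phenylsulfonyl)-2-[(E)-2-(2-{[(3R)-3-(TBSO)-2-methylpent-4-en-2-yl]oxy}-5-(TIPSO)phenyl)ethylidene]hept-5-enoate (both C4 epimers) | C/C(I)=C/C(S(=O)(=O)c1ccccc1)C/C(C(=O)OC)=C\Cc1cc(O[Si](C(C)C)(C(C)C)C(C)C)ccc1OC(C)(C)[C@H](O[Si](C)(C)C(C)(C)C)C=C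
F6 | step 17 | 9-BBN adduct of F5 at the terminal vinyl carbon (C8' alkylborane) | C/C(I)=C/C(S(=O)(=O)c1ccccc1)C/C(C(=O)OC)=C\Cc1cc(O[Si](C(C)C)(C(C)C)C(C)C)ccc1OC(C)(C)[C@H](O[Si](C)(C)C(C)(C)C)CCB1C2CCCC1CCC2
F7 | step 15 | diisobutyl[1-(methoxycarbonyl)ethenyl]alane | C=C(C(=O)OC)[Al](CC(C)C)CC(C)C
F8 | step 8 | 4-{2-[2-(TBSO)ethyl]-4-(TIPSO)phenoxy}-4-methyl-1-(trimethylsilyl)pent-1-yn-3-one | C[Si](C)(C)C#CC(=O)C(C)(C)Oc1ccc(O[Si](C(C)C)(C(C)C)C(C)C)cc1CCO[Si](C)(C)C(C)(C)C
F9 | step 8 | (3R)-4-{2-[2-(TBSO)ethyl]-4-(TIPSO)phenoxy}-4-methyl-1-(trimethylsilyl)pent-1-yn-3-ol | C[Si](C)(C)C#C[C@@H](O)C(C)(C)Oc1ccc(O[Si](C(C)C)(C(C)C)C(C)C)cc1CCO[Si](C)(C)C(C)(C)C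
F10 | step 8 | (3R)-4-{2-[2-(TBSO)ethyl]-4-(TIPSO)phenoxy}-4-methylpent-1-yn-3-ol | C#C[C@@H](O)C(C)(C)Oc1ccc(O[Si](C(C)C)(C(C)C)C(C)C)cc1CCO[Si](C)(C)C(C)(C)C
F0 | step 19 | none | none
A1 | alternative 1 | tris-TBS 14-membered aryl lactone (C11' as lactone carbonyl on O1; C3' CH2OTBS; 2'E,6'Z,10'R) | C/C1=C/CC/C(CO[Si](C)(C)C(C)(C)C)=C\Cc2cc(O[Si](C)(C)C(C)(C)C)ccc2OC(=O)[C@H](O[Si](C)(C)C(C)(C)C)CC1
A2 | alternative 1 | tris-silyl macrocyclic tertiary ether (C11' gem-dimethyl; 2'E,6'Z,10'R) | C/C1=C/CC/C(CO[Si](C)(C)C(C)(C)C)=C\Cc2cc(O[Si](C)(C)C(C)(C)C)ccc2OC(C)(C)[C@H](O[Si](C)(C)C(C)(C)C)CC1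
A3 | alternative 2 | seco (10'R)-10',11'-epoxy phenol ethyl ester with O4 pivalate (2'E,6'Z) | CC1(C)O[C@@H]1CC/C(C)=C\CC/C(C(=O)OCC)=C\Cc1cc(OC(=O)C(C)(C)C)ccc1O
A4 | alternative 2 | O4-pivaloyl derivative of the target's ethyl ester | C/C1=C/CC/C(C(=O)OCC)=C\Cc2cc(OC(=O)C(C)(C)C)ccc2OC(C)(C)[C@H](O)CC1
A5 | alternative 3 | seco fluoro aldehyde acid with C11' tertiary alcohol and O10' methoxymethyl ether (2'E,6'Z,10'R) | CC(C)(O)[C@H](OCOC)CC/C(C)=C\CC/C(C(=O)O)=C\Cc1cc(C=O)ccc1F
A6 | alternative 3 | formyl macrocyclic ether acid (O10' methoxymethyl) | C/C1=C/CC/C(C(=O)O)=C\Cc2cc(C=O)ccc2OC(C)(C)[C@H](OCOC)CC1
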